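**Retrosynthetic overview**

1. Endgame: the C9 enal comes from oxidative 1,3-transposition of an isopropenyl carbinol; the triene comes from a Horner–Wadsworth–Emmons reaction on a lactol; the lactol comes from a butenolide annulated onto a C2 α-ketol, which locks the CH2OAc/chain geometry.
2. The cis C1–OH/C2–acyl pair comes from a nitrile oxide cycloaddition to a C1=C2 cyclopentene (the isoxazoline is kept as a mask); C6 methyl carbinol by MeLi addition; C10 chain by allylation of an enol triflate and hydroboration.
3. Key disconnection: the C2–C3 and C1–C5 bonds of the cyclopentane, made together by a SmI2-catalysed radical-relay formal [3+2] cycloaddition of spiro-cyclopropyl ketone 5 with ethynyltrimethylsilane. Enabling feature: ring carbon C10 (the CH that carries the hydroxypropyl chain) is bonded to the spiro carbon C5 and can be carried as a ketone; its ketyl opens a cyclopropane (C3, C4, C5) spiro-fused at C5, so C3 (radical) and C5 (enolate carbon) become the termini of a three-carbon unit, while the oxygen on neighbouring C6 steers the face of C5.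
4. Ring order: cyclohexane (from cyclohexane-1,3-dione) → spiro cyclopropane → cyclopentene (key step) → isoxazoline (temporary) → butenolide (temporary, opened in the olefination).
5. Absolute configuration: CBS desymmetrisation of the achiral spiro dione; every later stereocentre is set under substrate control.

Key step: step 4

Remark: locants follow spiro[4.5]decane numbering of the target core (C1 carbinol CH; C2 CH bearing the trienyl chain; C3 and C4 CH2; C5 spiro carbon; C6 C(OH)CH3; C7 and C8 CH2; C9 alkylidene carbon; C10 CH bearing the 3-hydroxypropyl chain) and are kept for all intermediates instead of lowest-locant numbering; TBDPS = tert-butyldiphenylsilyl, TBS = tert-butyldimethylsilyl, TES = triethylsilyl, PMB = 4-methoxybenzyl; the sense of the CBS reduction in step 2 is assigned from the usual model with the quaternary spiro carbon as the large group.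

**Route**

Step 1
Reactants: 1 cyclohexane-1,3-dione; 2 (2-bromoethyl)diphenylsulfonium trifluoromethanesulfonate
Product: 3 spiro[2.5]octane-4,8-dione
Conditions: K2CO3, EtOAc, rt
Reagents that add atoms: none
Why: Spirocyclopropanation of a 1,3-dione by a vinylsulfonium salt formed in the flask (conjugate addition of the dione enolate, then ring closure of the sulfonium ylide with loss of Ph2S) is an established route to 2-spirocyclopropyl 1,3-diones; no stereocentre is formed.

Step 2
Reactants: 3 spiro[2.5]octane-4,8-dione
Product: 4 (R)-8-hydroxyspiro[2.5]octan-4-one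
Conditions: (S)-2-methyl-CBS-oxazaborolidine (10 mol %), BH3·SMe2 (0.6 equiv), THF, −30 °C; MeOH quench
Reagents that add atoms: none
Why: Corey–Bakshi–Shibata reduction distinguishes the two enantiotopic faces of either carbonyl group of the achiral dione and, with the quaternary spiro carbon as the large group, the (S)-catalyst should give the (R)-carbinol, the only stereocentre of 4 and the source of absolute configuration for the route.

Step 3
Reactants: 4 (R)-8-hydroxyspiro[2.5]octan-4-one
Product: 5 (R)-8-(tert-butyldiphenylsilyloxy)spiro[2.5]octan-4-one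
Conditions: TBDPSCl, imidazole, DMF, 40 °C
Reagents that add atoms: tert-butyl(chloro)diphenylsilane, CC(C)(C)[Si](Cl)(c1ccccc1)c1ccccc1
Why: Imidazole-promoted silylation of the secondary alcohol gives an acid-stable, bulky ether that will shield one face of the neighbouring spiro carbon in step 4; the stereocentre is untouched.

Step 4
Reactants: 5 (R)-8-(tert-butyldiphenylsilyloxy)spiro[2.5]octan-4-one; 6 ethynyltrimethylsilane
Product: 7 (5S,6R)-6-(TBDPS-oxy)-1-(trimethylsilyl)spiro[4.5]dec-1-en-10-one
Conditions: SmI2 (20 mol %), Sm metal (20 mol %), 6 (5 equiv), THF, 55 °C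
Reagents that add atoms: none
Why: Divalent samarium reduces the ketone (C10 of the product) to a ketyl whose spiro-fused cyclopropane, held bisected to the carbonyl, opens with release of ring strain to a primary C3 radical tethered to a trivalent-samarium enolate (C10=C5); the radical adds to the unsubstituted alkyne carbon of 6 (new C2–C3 bond), the α-silyl vinyl radical at C1 closes onto the enolate carbon C5 (new C1–C5 bond), and the new ketyl returns its electron to samarium, so the metal turns over. The closest known reaction type is the SmI2-catalysed radical-relay formal [3+2] cycloaddition of alkyl cyclopropyl ketones with alkynes. The cyclopentene is closed by a 5-exo-trig attack of the vinyl radical on the enolate carbon. The only new stereocentre, the quaternary spiro carbon C5, should be set by approach of C1 anti to the bulky silyloxy group on the adjacent carbon (C8 of 5, C6 of 7). The step needs regioselective addition at the terminal alkyne carbon, secured by the silyl group, which blocks its own carbon and stabilises the vinyl radical there; it also needs alkyne capture to outrun hydrogen abstraction from THF, secured by excess 6 and by Sm metal, which returns any trivalent samarium to the divalent state.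

Step 5
Reactants: 7 (5S,6R)-6-(TBDPS-oxy)-1-(trimethylsilyl)spiro[4.5]dec-1-en-10-one
Product: 8 (5S,6R)-6-(TBDPS-oxy)spiro[4.5]dec-1-en-10-one
Conditions: CF3CO2H, CH2Cl2, 0 °C to rt
Reagents that add atoms: none
Why: ipso-Protodesilylation of the vinylsilane (protonation at the silicon-bearing carbon, β-silyl cation, loss of silicon) leaves the C1=C2 alkene in place, and the TBDPS ether and the ketone tolerate the acid.

Step 6
Reactants: 9 2-(4-methoxybenzyloxy)acetaldehyde
Product: 10 2-(4-methoxybenzyloxy)acetaldehyde oxime (E/Z mixture)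
Conditions: NH2OH·HCl, NaOAc, EtOH/H2O, rt
Reagents that add atoms: hydroxylamine hydrochloride, Cl.NO
Why: Condensation of the aldehyde with hydroxylamine gives the oxime, whose geometry is irrelevant because it is converted to a linear nitrile oxide.

Step 7
Reactants: 8 (5S,6R)-6-(TBDPS-oxy)spiro[4.5]dec-1-en-10-one; 10 2-(4-methoxybenzyloxy)acetaldehyde oxime
Product: 13 isoxazoline ketone (8 carrying a 3-(PMB-oxymethyl)-2-isoxazoline cis-fused at C1–C2; ring O on C1; ring C3 on C2), via hydroximoyl chloride 11 (not isolated), via nitrile oxide 12 (not isolated)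
Conditions: N-chlorosuccinimide, DMF (cat.), CH2Cl2, rt; then 8, Et3N (slow addition), 0 °C to rt
Reagents that add atoms: none
Why: The Huisgen 1,3-dipolar cycloaddition of the nitrile oxide is suprafacial, so O on C1 and the C=N carbon on C2 must be cis; the dipole oxygen should go to the more hindered neopentyl-type C1, and the dipole should approach the cyclopentene face next to the flat C10 carbonyl and anti to the C6 silyloxy branch, which sets C1 and C2.

Step 8
Reactants: 13 isoxazoline ketone
Product: 15 C10 enol triflate of 13 (C9=C10 alkene), via potassium enolate 14 (not isolated)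
Conditions: KN(SiMe3)2, THF, −78 °C; then PhNTf2, −78 to 0 °C
Reagents that add atoms: N-phenylbis(trifluoromethanesulfonimide), O=S(=O)(N(c1ccccc1)S(=O)(=O)C(F)(F)F)C(F)(F)F
Why: The ketone can enolise only towards C9 because C5 is quaternary, so kinetic deprotonation and O-sulfonylation should give a single enol triflate.

Step 9
Reactants: 15 C10 enol triflate; 16 allyltributylstannane
Product: 17 10-allyl C9=C10 diene (allyl in place of OTf in 15)
Conditions: Pd(PPh3)4 (5 mol %), LiCl, THF, 65 °C
Reagents that add atoms: none
Why: Stille coupling of an enol triflate with an allylstannane is reliable even at hindered positions and creates no stereocentre.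

Step 10
Reactants: 17 10-allyl C9=C10 diene
Product: 18 C6 secondary alcohol (17 without TBDPS)
Conditions: Bu4NF, THF, 40 °C
Reagents that add atoms: none
Why: Fluoride cleaves the silyl ether, the only silicon group present, without affecting the isoxazoline, the PMB ether or the diene.

Step 11
Reactants: 18 C6 secondary alcohol
Product: 19 C6 ketone
Conditions: Dess–Martin periodinane, NaHCO3, CH2Cl2, rt
Reagents that add atoms: none
Why: Dess–Martin oxidation of the secondary alcohol is mild and cannot move the C9=C10 alkene into conjugation because C5 is quaternary; the temporary C6 stereocentre has done its work and is removed here.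

Step 12
Reactants: 19 C6 ketone
Product: 20 C6 methyl carbinol (OH cis to C1; CH3 cis to C4)
Conditions: MeLi, THF, −78 °C; aq. NH4Cl
Reagents that add atoms: methyllithium, [Li]C
Why: In this 1,2-addition of an organolithium, allylic strain with the C10 allyl group should hold the bulkier C1 arm of the spiro ring pseudoaxial, so the nucleophile should enter anti to it, which places CH3 cis to C4 and OH cis to C1 as in the target.

Step 13
Reactants: 20 C6 methyl carbinol
Product: 22 triol (10-(3-hydroxypropyl) cis to C1; C9–OH trans to that chain; C6–OH), via bis(alkylborane) 21 (not isolated)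
Conditions: BH3·SMe2 (4 equiv), THF, 0 °C to rt; then NaOH, H2O2, 0 °C
Reagents that add atoms: hydrogen peroxide, OO
Why: Hydroboration–oxidation converts the terminal alkene into the primary alcohol and adds boron to C9 and hydrogen to C10 of the ring alkene in a syn addition from the face opposite the isoxazoline-bearing C1 arm, which sets C10 (chain cis to C1) and a temporary C9 carbinol.

Step 14
Reactants: 22 triol
Product: 23 primary TBS ether of 22
Conditions: TBSCl, imidazole, CH2Cl2, 0 °C
Reagents that add atoms: tert-butyl(chloro)dimethylsilane, CC(C)(C)[Si](C)(C)Cl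
Why: Silylation is selective for the unhindered primary hydroxyl over the hindered secondary and the tertiary hydroxyls.

Step 15
Reactants: 23 primary TBS ether
Product: 24 C9 ketone
Conditions: Dess–Martin periodinane, NaHCO3, CH2Cl2, rt
Reagents that add atoms: none
Why: Dess–Martin oxidation under buffered conditions converts the only secondary alcohol into the ketone without epimerising the adjacent C10 and leaves the tertiary C6 alcohol untouched.

Step 16
Reactants: 24 C9 ketone
Product: 25 C9 isopropenyl carbinol
Conditions: CH2=C(CH3)MgBr, LaCl3·2LiCl (30 mol %), THF, 0 °C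
Reagents that add atoms: isopropenylmagnesium bromide, CC(=C)[Mg]Br
Why: Lanthanum-promoted Grignard 1,2-addition suppresses enolisation of the hindered ketone; the nucleophile is drawn entering anti to the C1 arm, but the C9 configuration is irrelevant because C9 becomes sp2 in step 27.

Step 17
Reactants: 25 C9 isopropenyl carbinol
Product: 27 β-hydroxy ketone (C1–OH cis to C2–C(=O)CH2OPMB), via hydroxy ketimine 26 (not isolated)
Conditions: Mo(CO)6, MeCN/H2O, 80 °C
Reagents that add atoms: water, O
Why: Reductive N–O cleavage of the isoxazoline by Mo(CO)6 and hydrolysis of the β-hydroxy imine unmask the cis β-hydroxy ketone without touching the alkene, and C1 and C2 keep their configuration.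

Step 18
Reactants: 27 β-hydroxy ketone
Product: 28 C1 triethylsilyl ether of 27
Conditions: Et3SiCl, imidazole, DMF, 0 °C to rt
Reagents that add atoms: chlorotriethylsilane, CC[Si](Cl)(CC)CC
Why: Silylation protects the only secondary hydroxyl for the oxidation in step 27, while the two tertiary hydroxyls do not react with the chlorosilane.

Step 19
Reactants: 28 C1 triethylsilyl ether
Product: 29 α-ketol (C2–C(=O)CH2OH)
Conditions: DDQ, CH2Cl2/pH 7 buffer, 0 °C
Reagents that add atoms: none
Why: Oxidative cleavage of the PMB ether by DDQ is neutral and leaves the silyl ethers, the β-silyloxy ketone and the isopropenyl group intact.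

Step 20
Reactants: 29 α-ketol
Product: 31 butenolide (C2 bears 5-oxo-2,5-dihydrofuran-3-yl), via phosphoranylidene acetate 30 (not isolated)
Conditions: Ph3P=C=C=O, toluene, 80 °C
Reagents that add atoms: (triphenylphosphoranylidene)ketene, O=C=C=P(c1ccccc1)(c1ccccc1)c1ccccc1
Why: Addition of the primary hydroxyl to the ketene ylide gives an acyl ylide that closes by intramolecular Wittig reaction onto the adjacent ketone (the known butenolide annulation of α-hydroxy ketones), and the ring fixes the future CH2O carbon and the chain carbon cis on the new C=C.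

Step 21
Reactants: 31 butenolide
Product: 32 lactol (C2 bears 5-hydroxy-2,5-dihydrofuran-3-yl; anomers)
Conditions: iBu2AlH, CH2Cl2, −78 °C; aq. potassium sodium tartrate
Reagents that add atoms: none
Why: Low-temperature hydride reduction of a lactone stops at the lactol, the tertiary alkoxides are inert, and a non-acidic work-up avoids dehydration to the furan.

Step 22
Reactants: 33 2-methylprop-2-en-1-ol; 34 1-bromo-3-methylbut-2-ene
Product: 36 6-methyl-2-methylidenehept-5-en-1-ol, via dilithio dianion 35 (not isolated)
Conditions: n-BuLi (2.2 equiv), TMEDA, Et2O, 0 °C to rt; then 34, −78 °C to rt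
Reagents that add atoms: none
Why: The O,C-dianion of methallyl alcohol is alkylated at the allylic carbon by the primary allylic bromide (SN2).

Step 23
Reactants: 36 6-methyl-2-methylidenehept-5-en-1-ol
Product: 37 2-(bromomethyl)-6-methylhepta-1,5-diene
Conditions: CBr4, PPh3, CH2Cl2, 0 °C
Reagents that add atoms: tetrabromomethane, BrC(Br)(Br)Br
Why: The Appel reaction converts the primary allylic alcohol into the bromide under neutral conditions.

Step 24
Reactants: 37 2-(bromomethyl)-6-methylhepta-1,5-diene
Product: 38 diethyl (6-methyl-2-methylidenehept-5-en-1-yl)phosphonate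
Conditions: P(OEt)3, neat, 130 °C
Reagents that add atoms: triethyl phosphite, CCOP(OCC)OCC
Why: The Michaelis–Arbuzov reaction of a primary allylic bromide gives the allylic phosphonate.

Step 25
Reactants: 32 lactol; 38 diethyl (6-methyl-2-methylidenehept-5-en-1-yl)phosphonate
Product: 40 trienyl alcohol (C2 bears (2Z,4E)-1-hydroxy-10-methyl-6-methylideneundeca-2,4,9-trien-2-yl), via lithiated phosphonate 39 (not isolated)
Conditions: n-BuLi, THF, −78 °C; then 32, −78 °C to rt
Reagents that add atoms: none
Why: Horner–Wadsworth–Emmons olefination of the open hydroxy-enal form of the lactol by the α-carbon of the lithiated allylic phosphonate should give the (E)-alkene, while the geometry of the trisubstituted alkene is carried over from the ring.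

Step 26
Reactants: 40 trienyl alcohol
Product: 41 allylic acetate of 40
Conditions: Ac2O, pyridine, CH2Cl2, 0 °C
Reagents that add atoms: acetic anhydride, CC(=O)OC(C)=O
Why: Acetylation occurs at the only primary hydroxyl, and the two tertiary hydroxyls do not react under these conditions.

Step 27
Reactants: 41 allylic acetate
Product: 42 bis-silylated enal (C9=C(CH3)CHO with CHO cis to C8)
Conditions: pyridinium chlorochromate (C5H5NH[CrO3Cl]), NaOAc, 4 Å molecular sieves, CH2Cl2, rt
Reagents that add atoms: none
Why: In the Babler–Dauben oxidative 1,3-transposition the tertiary allylic chromate ester undergoes a [3,3]-shift to the primary allylic chromate, which is oxidised to the enal; a chair transition state with the CH2–O–Cr terminus turned towards the unsubstituted C8 side should place CHO cis to C8 and CH3 cis to C10.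

Step 28
Reactants: 42 bis-silylated enal
Product: 43 target CNP0204268.1
Conditions: HF·pyridine, pyridine, THF, 0 °C
Reagents that add atoms: none
Why: Buffered fluoride cleaves the TES and TBS ethers and should leave the acetate, the enal and the triene untouched.

**Compound list**

1 | cyclohexane-1,3-dione | O=C1CCCC(=O)C1 | starting material
2 | (2-bromoethyl)diphenylsulfonium trifluoromethanesulfonate | BrCC[S+](c1ccccc1)c1ccccc1.[O-]S(=O)(=O)C(F)(F)F | starting material
3 | spiro[2.5]octane-4,8-dione | O=C1CCCC(=O)C12CC2 | intermediate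
4 | (R)-8-hydroxyspiro[2.5]octan-4-one | O=C1CCC[C@@H](O)C12CC2 | intermediate
5 | (R)-8-(tert-butyldiphenylsilyloxy)spiro[2.5]octan-4-one | O=C1CCC[C@@H](O[Si](c3ccccc3)(c4ccccc4)C(C)(C)C)C12CC2 | intermediate
6 | ethynyltrimethylsilane | C#C[Si](C)(C)C | starting material
7 | (5S,6R)-6-(TBDPS-oxy)-1-(trimethylsilyl)spiro[4.5]dec-1-en-10-one (C1–C5 bond anti to the C6 silyloxy group) | C[Si](C)(C)C1=CCC[C@]12C(=O)CCC[C@H]2O[Si](c3ccccc3)(c4ccccc4)C(C)(C)C | intermediate
8 | (5S,6R)-6-(TBDPS-oxy)spiro[4.5]dec-1-en-10-one | C1=CCC[C@]12C(=O)CCC[C@H]2O[Si](c3ccccc3)(c4ccccc4)C(C)(C)C | intermediate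
9 | 2-(4-methoxybenzyloxy)acetaldehyde | O=CCOCc1ccc(OC)cc1 | starting material
10 | 2-(4-methoxybenzyloxy)acetaldehyde oxime (E/Z mixture) | ON=CCOCc1ccc(OC)cc1 | intermediate
11 | N-hydroxy-2-(4-methoxybenzyloxy)acetimidoyl chloride | ON=C(Cl)COCc1ccc(OC)cc1 | intermediate (not isolated)
12 | 2-(4-methoxybenzyloxy)acetonitrile oxide | [O-][N+]#CCOCc1ccc(OC)cc1 | intermediate (not isolated)
13 | isoxazoline ketone: 8 carrying a 3-(PMB-oxymethyl)-2-isoxazoline cis-fused at C1–C2 (ring O on C1, ring C3 on C2, heterocycle on the face next to C10 and anti to C6–O) | COc1ccc(COCC2=NO[C@@H]3[C@H]2CC[C@]34C(=O)CCC[C@H]4O[Si](c5ccccc5)(c6ccccc6)C(C)(C)C)cc1 | intermediate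
14 | potassium C9=C10 enolate of 13 | COc1ccc(COCC2=NO[C@@H]3[C@H]2CC[C@]34C([O-])=CCC[C@H]4O[Si](c5ccccc5)(c6ccccc6)C(C)(C)C)cc1.[K+] | intermediate (not isolated)
15 | C10 enol triflate of 13 (C9=C10 alkene) | COc1ccc(COCC2=NO[C@@H]3[C@H]2CC[C@]34C(OS(=O)(=O)C(F)(F)F)=CCC[C@H]4O[Si](c5ccccc5)(c6ccccc6)C(C)(C)C)cc1 | intermediate
16 | allyltributylstannane | C=CC[Sn](CCCC)(CCCC)CCCC | starting material
17 | 10-allyl C9=C10 diene (allyl in place of OTf in 15) | COc1ccc(COCC2=NO[C@@H]3[C@H]2CC[C@]34C(CC=C)=CCC[C@H]4O[Si](c5ccccc5)(c6ccccc6)C(C)(C)C)cc1 | intermediate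
18 | C6 secondary alcohol (17 without TBDPS) | COc1ccc(COCC2=NO[C@@H]3[C@H]2CC[C@]34C(CC=C)=CCC[C@H]4O)cc1 | intermediate
19 | C6 ketone | COc1ccc(COCC2=NO[C@@H]3[C@H]2CC[C@]34C(CC=C)=CCCC4=O)cc1 | intermediate
20 | C6 methyl carbinol (OH cis to C1, CH3 cis to C4) | COc1ccc(COCC2=NO[C@@H]3[C@H]2CC[C@]34C(CC=C)=CCC[C@]4(C)O)cc1 | intermediate
21 | bis(alkylborane) (BH2 on C9 and on the chain terminus; drawn without the borate of the tertiary alcohol) | COc1ccc(COCC2=NO[C@@H]3[C@H]2CC[C@]34[C@H](CCC[BH2])[C@@H]([BH2])CC[C@]4(C)O)cc1 | intermediate (not isolated)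
22 | triol (10-(3-hydroxypropyl) cis to C1; C9–OH trans to that chain; C6–OH) | COc1ccc(COCC2=NO[C@@H]3[C@H]2CC[C@]34[C@H](CCCO)[C@@H](O)CC[C@]4(C)O)cc1 | intermediate
23 | primary TBS ether of 22 | COc1ccc(COCC2=NO[C@@H]3[C@H]2CC[C@]34[C@H](CCCO[Si](C)(C)C(C)(C)C)[C@@H](O)CC[C@]4(C)O)cc1 | intermediate
24 | C9 ketone | COc1ccc(COCC2=NO[C@@H]3[C@H]2CC[C@]34[C@H](CCCO[Si](C)(C)C(C)(C)C)C(=O)CC[C@]4(C)O)cc1 | intermediate
25 | C9 isopropenyl carbinol (isopropenyl drawn anti to C1) | COc1ccc(COCC2=NO[C@@H]3[C@H]2CC[C@]34[C@H](CCCO[Si](C)(C)C(C)(C)C)[C@@](O)(C(C)=C)CC[C@]4(C)O)cc1 | intermediate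
26 | β-hydroxy N–H ketimine | COc1ccc(COCC(=N)[C@@H]2CC[C@]3([C@H](CCCO[Si](C)(C)C(C)(C)C)[C@@](O)(C(C)=C)CC[C@]3(C)O)[C@@H]2O)cc1 | intermediate (not isolated)
27 | β-hydroxy ketone (C1–OH cis to C2–C(=O)CH2OPMB) | COc1ccc(COCC(=O)[C@@H]2CC[C@]3([C@H](CCCO[Si](C)(C)C(C)(C)C)[C@@](O)(C(C)=C)CC[C@]3(C)O)[C@@H]2O)cc1 | intermediate
28 | C1 triethylsilyl ether of 27 | COc1ccc(COCC(=O)[C@@H]2CC[C@]3([C@H](CCCO[Si](C)(C)C(C)(C)C)[C@@](O)(C(C)=C)CC[C@]3(C)O)[C@@H]2O[Si](CC)(CC)CC)cc1 | intermediate
29 | α-ketol (C2–C(=O)CH2OH) | OCC(=O)[C@@H]1CC[C@]2([C@H](CCCO[Si](C)(C)C(C)(C)C)[C@@](O)(C(C)=C)CC[C@]2(C)O)[C@@H]1O[Si](CC)(CC)CC | intermediate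
30 | (triphenylphosphoranylidene)acetate ester of 29 | O=C(COC(=O)C=P(c1ccccc1)(c1ccccc1)c1ccccc1)[C@@H]2CC[C@]3([C@H](CCCO[Si](C)(C)C(C)(C)C)[C@@](O)(C(C)=C)CC[C@]3(C)O)[C@@H]2O[Si](CC)(CC)CC | intermediate (not isolated)
31 | butenolide (C2 bears 5-oxo-2,5-dihydrofuran-3-yl) | O=C1C=C(CO1)[C@@H]2CC[C@]3([C@H](CCCO[Si](C)(C)C(C)(C)C)[C@@](O)(C(C)=C)CC[C@]3(C)O)[C@@H]2O[Si](CC)(CC)CC | intermediate
32 | lactol (C2 bears 5-hydroxy-2,5-dihydrofuran-3-yl; anomers) | OC1C=C(CO1)[C@@H]2CC[C@]3([C@H](CCCO[Si](C)(C)C(C)(C)C)[C@@](O)(C(C)=C)CC[C@]3(C)O)[C@@H]2O[Si](CC)(CC)CC | intermediate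
33 | 2-methylprop-2-en-1-ol | C=C(C)CO | starting material
34 | 1-bromo-3-methylbut-2-ene | CC(C)=CCBr | starting material
35 | dilithio dianion of 33 | [Li+].[Li+].[CH2-]C(=C)C[O-] | intermediate (not isolated)
36 | 6-methyl-2-methylidenehept-5-en-1-ol | C=C(CO)CCC=C(C)C | intermediate
37 | 2-(bromomethyl)-6-methylhepta-1,5-diene | C=C(CBr)CCC=C(C)C | intermediate
38 | diethyl (6-methyl-2-methylidenehept-5-en-1-yl)phosphonate | CCOP(=O)(OCC)CC(=C)CCC=C(C)C | intermediate
39 | α-lithio derivative of 38 | [Li+].CCOP(=O)(OCC)[CH-]C(=C)CCC=C(C)C | intermediate (not isolated)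
40 | trienyl alcohol (C2 bears (2Z,4E)-1-hydroxy-10-methyl-6-methylideneundeca-2,4,9-trien-2-yl) | C=C(/C=C/C=C(\CO)[C@@H]1CC[C@]2([C@H](CCCO[Si](C)(C)C(C)(C)C)[C@@](O)(C(C)=C)CC[C@]2(C)O)[C@@H]1O[Si](CC)(CC)CC)CCC=C(C)C | intermediate
41 | allylic acetate of 40 | C=C(/C=C/C=C(\COC(C)=O)[C@@H]1CC[C@]2([C@H](CCCO[Si](C)(C)C(C)(C)C)[C@@](O)(C(C)=C)CC[C@]2(C)O)[C@@H]1O[Si](CC)(CC)CC)CCC=C(C)C | intermediate
42 | bis-silylated enal (C1–OTES, chain OTBS; C9=C(CH3)CHO with CHO cis to C8) | C=C(/C=C/C=C(\COC(C)=O)[C@@H]1CC[C@]2([C@H](CCCO[Si](C)(C)C(C)(C)C)/C(=C(\C)C=O)CC[C@]2(C)O)[C@@H]1O[Si](CC)(CC)CC)CCC=C(C)C | intermediate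
43 | CNP0204268.1 | C=C(/C=C/C=C(\COC(C)=O)[C@@H]1CC[C@]2([C@H](CCCO)/C(=C(\C)C=O)CC[C@]2(C)O)[C@@H]1O)CCC=C(C)C | target

**Step count and risks**

Total step count: 28. Longest linear sequence: 24 steps (steps 1–5, 7–21 and 25–28); the oxime (step 6) and the phosphonate (steps 22–24) are side branches.

Most likely to fail, first: step 4. The ring-opened primary radical may abstract hydrogen from THF before it is captured by the alkyne, and samarium may be trapped in the trivalent state so that turnover stops. Fallback: setting out from 5, Me3SiI (CH2Cl2, −20 °C) should open the cyclopropyl ketone to the γ-iodo trimethylsilyl enol ether F1. Alkylation of lithiated acetaldehyde N,N-dimethylhydrazone (LiN(iPr)2, THF, −78 °C) with this primary iodide, followed by hydrolysis of hydrazone and silyl enol ether in the same flask (aq. oxalic acid), should give the keto aldehyde F2. Intramolecular aldol addition (K2CO3, MeOH, 0 °C) should form the C1–C5 bond anti to the silyloxy group and give the spiro β-hydroxy ketone F3. Dehydration with the Burgess reagent, which can only occur towards C2, rejoins the route at 8.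

Second: step 13. Borane may reduce the C=N bond of the isoxazoline in competition with the slow hydroboration of the hindered ring alkene, and facial selectivity at C10 may be eroded. Fallback: setting out from 20, 9-BBN (THF, rt; then NaOH, H2O2) should hydroborate only the terminal alkene and give the primary alcohol F4, which is silylated (TBSCl, imidazole) to the silyl ether F5. Epoxidation with VO(acac)2 and t-BuOOH, directed by the tertiary homoallylic C6 hydroxyl, should deliver oxygen to the C9=C10 face syn to that hydroxyl and give the epoxide F6. Meinwald rearrangement (BF3·OEt2, CH2Cl2, −78 °C) opens the epoxide at tertiary C10 and shifts hydride from C9 to C10 anti to the departing oxygen. This gives the same C10 configuration and the C9 ketone directly, rejoining the route at 24.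

Third: step 27. The chromium oxidant may attack the conjugated triene, and control of the enal geometry may be poor. Fallback: setting out from 41, catalytic Ph3SiOReO3 (Et2O, 0 °C) should isomerise the tertiary allylic alcohol by 1,3-transposition, under equilibrating conditions, to the primary allylic alcohol F7. Selective allylic oxidation with MnO2 (CH2Cl2, rt), which does not touch the triene, the acetate or the non-allylic alcohols, rejoins the route at 42.

Further compounds
F1 | step 4 | γ-iodo trimethylsilyl enol ether: (R)-6-(TBDPS-oxy)-2-(2-iodoethyl)-1-(trimethylsilyloxy)cyclohex-1-ene | C[Si](C)(C)OC1=C(CCI)[C@H](O[Si](c2ccccc2)(c3ccccc3)C(C)(C)C)CCC1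
F2 | step 4 | keto aldehyde: 4-[(3R)-3-(TBDPS-oxy)-2-oxocyclohexyl]butanal (epimers at the ring CH) | O=CCCCC1C(=O)CCC[C@H]1O[Si](c2ccccc2)(c3ccccc3)C(C)(C)C
F3 | step 4 | spiro β-hydroxy ketone: (5S,6R)-6-(TBDPS-oxy)-1-hydroxyspiro[4.5]decan-10-one (C1 epimers) | OC1CCC[C@]12C(=O)CCC[C@H]2O[Si](c3ccccc3)(c4ccccc4)C(C)(C)C
F4 | step 13 | primary alcohol: 20 with 3-hydroxypropyl in place of allyl | COc1ccc(COCC2=NO[C@@H]3[C@H]2CC[C@]34C(CCCO)=CCC[C@]4(C)O)cc1
F5 | step 13 | TBS ether of F4 | COc1ccc(COCC2=NO[C@@H]3[C@H]2CC[C@]34C(CCCO[Si](C)(C)C(C)(C)C)=CCC[C@]4(C)O)cc1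
F6 | step 13 | C9–C10 epoxide of F5 (oxygen syn to the C6 hydroxyl) | COc1ccc(COCC2=NO[C@@H]3[C@H]2CC[C@]34[C@]5(CCCO[Si](C)(C)C(C)(C)C)O[C@@H]5CC[C@]4(C)O)cc1
F7 | step 27 | primary allylic alcohol: 42 with CH2OH in place of CHO | C=C(/C=C/C=C(\COC(C)=O)[C@@H]1CC[C@]2([C@H](CCCO[Si](C)(C)C(C)(C)C)/C(=C(\C)CO)CC[C@]2(C)O)[C@@H]1O[Si](CC)(CC)CC)CCC=C(C)C
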